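**Plan**

Numbering: ring A is the catechol ring; ring B the carbocycle (C1 pyrone-bearing, C2 and C3 acid-bearing, C4 olefinic); ring C the pyrone (O1', C2' carbonyl, C3', C4' on C1, C5', C6' with CO2H). The target is the trans (1R,2S) isomer.
Enabling feature: C4' is the only atom of ring C bonded to C1, so it can begin as the ketone of a C1 acylpyruvate whose enol oxygen on C6' is already O1'; a phosphonoacetyl group on that oxygen supplies C2' and C3'.
Cuts: ester and ether protecting groups; C3'=C4' (olefination) and O1'–C2' (enol acylation); C4'–C5' (acylation of a pyruvate enol silane); C1–CO2 (malonate decarboxylation); C3=C4 and C1–C2 (aldol condensation, Michael addition); C1–aryl (copper-catalysed malonate arylation).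
Forward order: ring A is bought, ring B is closed by an amine-catalysed Michael/aldol domino, the C1 carboxyl is extended to the acylpyruvate, ring C is closed last, then the protecting groups are removed.
Stereochemistry: C2 comes from the catalyst-controlled Michael addition; C1 is set trans to C2 by acid-catalysed equilibration at the C4' ketone stage, where only C1 can epimerise; the key step creates no stereocentre.

Key step: step 10

Remark: the sense of induction in step 2 is assigned from the usual shielding model of diarylprolinol silyl ethers (attack on the E,s-trans iminium ion anti to the diarylmethyl group); if the antipode were to form, the (R)-catalyst would be used instead.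

**Route**

Step 1
Reactants: 1 2-bromo-4,5-dimethoxybenzaldehyde; 2 diallyl malonate
Product: 3 diallyl 2-(2-formyl-4,5-dimethoxyphenyl)malonate
Conditions: CuI (10 mol%), 2-picolinic acid (20 mol%), Cs2CO3, 1,4-dioxane, 70 °C
Reagents that add atoms: none
Why: Copper-catalysed α-arylation of a malonate (Hurtley-type coupling) is assisted by the ortho formyl group of the aryl bromide and, unlike a zerovalent palladium catalyst, leaves the allyl esters intact.

Step 2
Reactants: 3 diallyl 2-(2-formyl-4,5-dimethoxyphenyl)malonate; 4 ethyl (E)-4-oxobut-2-enoate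
Product: 6 1,1-diallyl 2-ethyl (2R)-3-formyl-6,7-dimethoxy-2H-naphthalene-1,1,2-tricarboxylate, via Michael adduct 5 (not isolated)
Conditions: (S)-2-[diphenyl(trimethylsilyloxy)methyl]pyrrolidine (20 mol%), PhCO2H (20 mol%), toluene, rt
Reagents that add atoms: none
Why: Iminium–enamine domino Michael/aldol condensation: the malonate carbon should add to the ester-bearing β-carbon of the E-iminium ion on the face remote from the diphenyl(silyloxy)methyl group, which sets C2, and the enamine so formed condenses with the aryl aldehyde to close ring B as the conjugated enal.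

Step 3
Reactants: 6 ring B enal
Product: 7 (2R)-1,1-bis(allyloxycarbonyl)-2-(ethoxycarbonyl)-6,7-dimethoxy-1,2-dihydronaphthalene-3-carboxylic acid
Conditions: NaClO2, NaH2PO4, 2-methyl-2-butene, t-BuOH–H2O, 0 °C → rt
Reagents that add atoms: sodium chlorite, [Na+].[O-]Cl=O
Why: Pinnick oxidation converts the enal into the acid in a buffered medium that should not disturb C2–H, the alkene scavenger keeping hypochlorous acid away from the allyl esters.

Step 4
Reactants: 7 C3 carboxylic acid
Product: 8 1,1-diallyl 2-ethyl 3-methyl (2R)-6,7-dimethoxy-2H-naphthalene-1,1,2,3-tetracarboxylate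
Conditions: TMSCHN2, toluene–MeOH, 0 °C
Reagents that add atoms: (trimethylsilyl)diazomethane, C[Si](C)(C)C=[N+]=[N-]
Why: Diazoalkane O-methylation esterifies the acid without base, so the C3 carboxyl is told apart from the C1 carboxyls that are freed next.

Step 5
Reactants: 8 tetraester
Product: 10 (1RS,2S)-2-(ethoxycarbonyl)-6,7-dimethoxy-3-(methoxycarbonyl)-1,2-dihydronaphthalene-1-carboxylic acid (C1 epimers), via malonic diacid 9 (not isolated)
Conditions: Pd(PPh3)4 (5 mol%), morpholine, THF, rt; 1 M HCl wash; toluene, 90 °C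
Reagents that add atoms: none
Why: Tsuji–Trost deallylation with morpholine as allyl acceptor frees only the two C1 carboxyls and the arylmalonic acid loses CO2 on warming; protonation of the enol sets C1 without control (probably mainly cis, anti to the C2 ester), which step 8 corrects.

Step 6
Reactants: 11 methyl pyruvate
Product: 12 methyl 2-(trimethylsilyloxy)acrylate
Conditions: TMSCl, Et3N, CH2Cl2, 0 °C → rt
Reagents that add atoms: chlorotrimethylsilane, C[Si](C)(C)Cl
Why: Silyl enol ether formation by amine-mediated O-silylation of the readily enolised α-keto ester gives the known 2-siloxyacrylate, the carbon nucleophile for step 7.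

Step 7
Reactants: 10 C1 carboxylic acid (C1 epimers); 12 methyl 2-(trimethylsilyloxy)acrylate
Product: 14 2-ethyl 3-methyl (1RS,2S)-1-[(Z)-3-hydroxy-4-methoxy-4-oxobut-2-enoyl]-6,7-dimethoxy-1,2-dihydronaphthalene-2,3-dicarboxylate (C1 epimers), via acid chloride 13 (not isolated)
Conditions: (COCl)2, DMF (cat.), CH2Cl2, 0 °C → rt, evaporate; 12, ZnCl2, CH2Cl2–Et2O, 0 °C → rt
Reagents that add atoms: none
Why: Lewis-acid-promoted C-acylation of a silyl enol ether by an acid chloride (a Mukaiyama-type crossed Claisen acylation) forms C4'–C5' without base, so no ketene arises from the α-aryl acid chloride and C2–H is not exposed; loss of Me3SiCl leaves the acylpyruvate as its chelated Z-enol.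

Step 8
Reactants: 14 acylpyruvate (C1 epimers)
Product: 15 2-ethyl 3-methyl (1S,2S)-1-[(Z)-3-hydroxy-4-methoxy-4-oxobut-2-enoyl]-6,7-dimethoxy-1,2-dihydronaphthalene-2,3-dicarboxylate
Conditions: TsOH·H2O (20 mol%), CHCl3, 50 °C
Reagents that add atoms: none
Why: Acid-catalysed keto–enol equilibration (thermodynamic epimerisation) acts only at C1, which is α to the C4' ketone, whereas the ester-bound C2 does not enolise under acid; the trans isomer with both substituents pseudoaxial avoids the peri contact with H8 and the allylic strain against the C3 ester, so C1 should settle trans to the catalyst-set C2.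

Step 9
Reactants: 15 trans acylpyruvate
Product: 16 2-ethyl 3-methyl (1S,2S)-1-[(Z)-3-{[2-(diethoxyphosphoryl)acetyl]oxy}-4-methoxy-4-oxobut-2-enoyl]-6,7-dimethoxy-1,2-dihydronaphthalene-2,3-dicarboxylate
Conditions: (EtO)2P(O)CH2CO2H, (COCl)2, DMF (cat.), CH2Cl2, 0 °C; then 15, pyridine, CH2Cl2, −40 → 0 °C
Reagents that add atoms: 2-(diethoxyphosphoryl)acetic acid, CCOP(=O)(CC(=O)O)OCC
Why: Enol O-acylation by an acid chloride with pyridine: the acylpyruvate rests as the chelated Z-enol with its hydroxyl on C6', the oxygen on C4' is shielded by the branched C1 substituent, and low temperature without a nucleophilic catalyst should suppress acyl transfer between the two oxygens.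

Step 10
Reactants: 16 enol phosphonoacetate
Product: 17 2-ethyl 3-methyl (1R,2S)-6,7-dimethoxy-1-[6-(methoxycarbonyl)-2-oxo-2H-pyran-4-yl]-1,2-dihydronaphthalene-2,3-dicarboxylate
Conditions: LiCl, iPr2NEt, MeCN, 0 °C → rt
Reagents that add atoms: none
Why: Intramolecular Horner–Wadsworth–Emmons olefination: lithium chelation between the phosphoryl and acyl oxygens lets iPr2NEt deprotonate the phosphonoacetate CH2 (C3'), the carbanion adds to the C4' ketone, and the oxaphosphetane collapses with loss of lithium diethyl phosphate to form C3'=C4'. The closest known reaction type is the closure of phosphonoacetates of 2-acylphenols and of enolised 1,3-dicarbonyl compounds to coumarins and 2-pyrones. Ring C closes in a 6-exo-trig mode, the Z geometry of the C5'=C6' enol ester holding O1' and the C4' carbonyl cis so that the six-membered transition state is unstrained. No stereocentre is formed; the amine is too weak to remove C2–H, and any enolisation of C4' towards C1 can only return the favoured trans isomer. The selectivity needed is attack on the C4' ketone in preference to the ester carbonyls and to acyl transfer of the enol ester: the ketone is the most electrophilic carbonyl within reach, attack on the C6' ester would give a five-membered ring, and elimination to the aromatic 2-pyrone makes the closure irreversible.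

Step 11
Reactants: 17 protected target
Product: 18 2-ethyl 3-methyl (1R,2S)-6,7-dihydroxy-1-[6-(methoxycarbonyl)-2-oxo-2H-pyran-4-yl]-1,2-dihydronaphthalene-2,3-dicarboxylate
Conditions: BBr3 (8 equiv), CH2Cl2, −78 → 0 °C; MeOH, then H2O
Reagents that add atoms: none
Why: Lewis-acid dealkylation of the aryl methyl ethers by BBr3 frees the catechol, and at or below 0 °C the alkyl esters and the pyrone lactone should survive.

Step 12
Reactants: 18 catechol triester
Product: 19 (1R,2S)-1-(6-carboxy-2-oxo-2H-pyran-4-yl)-6,7-dihydroxy-1,2-dihydronaphthalene-2,3-dicarboxylic acid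
Conditions: 6 M HCl–1,4-dioxane (1:1), 80 °C, argon
Reagents that add atoms: water, O
Why: Acid-catalysed ester hydrolysis cleaves the three alkyl esters without base, so the pyrone is not opened, the C3=C4 double bond does not migrate and the trans diad, being the more stable arrangement, is kept.

**Compound list**

1 | 2-bromo-4,5-dimethoxybenzaldehyde | COc1cc(Br)c(C=O)cc1OC | starting material
2 | diallyl malonate | C=CCOC(=O)CC(=O)OCC=C | starting material
3 | diallyl 2-(2-formyl-4,5-dimethoxyphenyl)malonate | COc1cc(C=O)c(C(C(=O)OCC=C)C(=O)OCC=C)cc1OC | intermediate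
4 | ethyl (E)-4-oxobut-2-enoate | CCOC(=O)/C=C/C=O | starting material
5 | diallyl 2-[(2R)-1-ethoxy-1,4-dioxobutan-2-yl]-2-(2-formyl-4,5-dimethoxyphenyl)malonate (Michael adduct, aldehyde form of the catalyst-bound enamine) | O=CC[C@@H](C(=O)OCC)C(C(=O)OCC=C)(C(=O)OCC=C)c1cc(OC)c(OC)cc1C=O | intermediate (not isolated)
6 | 1,1-diallyl 2-ethyl (2R)-3-formyl-6,7-dimethoxy-2H-naphthalene-1,1,2-tricarboxylate | O=CC1=Cc2cc(OC)c(OC)cc2C(C(=O)OCC=C)(C(=O)OCC=C)[C@@H]1C(=O)OCC | intermediate
7 | (2R)-1,1-bis(allyloxycarbonyl)-2-(ethoxycarbonyl)-6,7-dimethoxy-1,2-dihydronaphthalene-3-carboxylic acid | O=C(O)C1=Cc2cc(OC)c(OC)cc2C(C(=O)OCC=C)(C(=O)OCC=C)[C@@H]1C(=O)OCC | intermediate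
8 | 1,1-diallyl 2-ethyl 3-methyl (2R)-6,7-dimethoxy-2H-naphthalene-1,1,2,3-tetracarboxylate | COC(=O)C1=Cc2cc(OC)c(OC)cc2C(C(=O)OCC=C)(C(=O)OCC=C)[C@@H]1C(=O)OCC | intermediate
9 | (2R)-2-(ethoxycarbonyl)-6,7-dimethoxy-3-(methoxycarbonyl)-2H-naphthalene-1,1-dicarboxylic acid | COC(=O)C1=Cc2cc(OC)c(OC)cc2C(C(=O)O)(C(=O)O)[C@@H]1C(=O)OCC | intermediate (not isolated)
10 | (1RS,2S)-2-(ethoxycarbonyl)-6,7-dimethoxy-3-(methoxycarbonyl)-1,2-dihydronaphthalene-1-carboxylic acid, mixture of C1 epimers | COC(=O)C1=Cc2cc(OC)c(OC)cc2C(C(=O)O)[C@@H]1C(=O)OCC | intermediate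
11 | methyl pyruvate | CC(=O)C(=O)OC | starting material
12 | methyl 2-(trimethylsilyloxy)acrylate | C=C(O[Si](C)(C)C)C(=O)OC | intermediate
13 | 2-ethyl 3-methyl (1RS,2S)-1-(chlorocarbonyl)-6,7-dimethoxy-1,2-dihydronaphthalene-2,3-dicarboxylate, mixture of C1 epimers | COC(=O)C1=Cc2cc(OC)c(OC)cc2C(C(=O)Cl)[C@@H]1C(=O)OCC | intermediate (not isolated)
14 | 2-ethyl 3-methyl (1RS,2S)-1-[(Z)-3-hydroxy-4-methoxy-4-oxobut-2-enoyl]-6,7-dimethoxy-1,2-dihydronaphthalene-2,3-dicarboxylate, mixture of C1 epimers (acylpyruvate, enol form) | COC(=O)C1=Cc2cc(OC)c(OC)cc2C(C(=O)/C=C(\O)C(=O)OC)[C@@H]1C(=O)OCC | intermediate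
15 | 2-ethyl 3-methyl (1S,2S)-1-[(Z)-3-hydroxy-4-methoxy-4-oxobut-2-enoyl]-6,7-dimethoxy-1,2-dihydronaphthalene-2,3-dicarboxylate (trans) | COC(=O)C1=Cc2cc(OC)c(OC)cc2[C@@H](C(=O)/C=C(\O)C(=O)OC)[C@@H]1C(=O)OCC | intermediate
16 | 2-ethyl 3-methyl (1S,2S)-1-[(Z)-3-{[2-(diethoxyphosphoryl)acetyl]oxy}-4-methoxy-4-oxobut-2-enoyl]-6,7-dimethoxy-1,2-dihydronaphthalene-2,3-dicarboxylate | COC(=O)C1=Cc2cc(OC)c(OC)cc2[C@@H](C(=O)/C=C(\OC(=O)CP(=O)(OCC)OCC)C(=O)OC)[C@@H]1C(=O)OCC | intermediate
17 | 2-ethyl 3-methyl (1R,2S)-6,7-dimethoxy-1-[6-(methoxycarbonyl)-2-oxo-2H-pyran-4-yl]-1,2-dihydronaphthalene-2,3-dicarboxylate | COC(=O)C1=Cc2cc(OC)c(OC)cc2[C@@H](c2cc(C(=O)OC)oc(=O)c2)[C@@H]1C(=O)OCC | intermediate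
18 | 2-ethyl 3-methyl (1R,2S)-6,7-dihydroxy-1-[6-(methoxycarbonyl)-2-oxo-2H-pyran-4-yl]-1,2-dihydronaphthalene-2,3-dicarboxylate | COC(=O)C1=Cc2cc(O)c(O)cc2[C@@H](c2cc(C(=O)OC)oc(=O)c2)[C@@H]1C(=O)OCC | intermediate
19 | (1R,2S)-1-(6-carboxy-2-oxo-2H-pyran-4-yl)-6,7-dihydroxy-1,2-dihydronaphthalene-2,3-dicarboxylic acid (CNP0195322.1) | O=C(O)C1=Cc2cc(O)c(O)cc2[C@@H](c2cc(C(=O)O)oc(=O)c2)[C@@H]1C(=O)O | target

**Summary**

Total steps: 12. Longest linear sequence: 11 steps (1 to 19 through steps 1–5 and 7–12); step 6 prepares 12 on a one-step branch.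

Steps most likely to fail:

Step 9. The acyl group may land on, or migrate to, the C4' enol oxygen by acyl transfer across the chelate, and the activated enol ester may hydrolyse during isolation; a misplaced acyl group would later close to the isomeric pyrone. The fallback sets out from 15: heating with (triphenylphosphoranylidene)ketene in toluene at 80 °C lets the acidic enol add across the cumulated ylide with no amine and no acyl chloride present, giving the enol (triphenylphosphoranylidene)acetate F1 in the flask. Its intramolecular Wittig olefination at the C4' ketone closes the same C3'=C4' bond, and the route is rejoined at 17.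

Step 7. The electron-rich α-aryl acid chloride may ionise under the Lewis acid, with loss of CO and aromatisation to a naphthalene, and the siloxyacrylate may prove too weak a nucleophile. The fallback sets out from 10: Steglich thioesterification (EtSH, EDC·HCl, DMAP cat.) gives the S-ethyl thioester F2, and Fukuyama reduction (Et3SiH, Pd/C, acetone) gives the C1 aldehyde F3. A BF3·OEt2-mediated Mukaiyama aldol addition of 12 at −78 °C then gives the β-hydroxy-α-keto ester F4, and Dess–Martin oxidation of the carbinol returns the acylpyruvate 14, which enters step 8 as before.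

Step 2. The tertiary malonate carbon may add too slowly to the iminium ion of the bulky catalyst, since the quaternary C1 is formed next to C2, or the addition may reverse with loss of enantiomeric purity. The fallback sets out from 3 and 4: the same domino run with pyrrolidine and PhCO2H gives the racemic enal F5, and Pinnick oxidation gives the racemic acid F6. Fractional crystallisation of its salt with 1-phenylethylamine (whichever enantiomer gives the less soluble salt of the 2R acid) gives the salt F7, from which dilute HCl liberates 7.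

Further compounds
F1 | step 9 | 2-ethyl 3-methyl (1S,2S)-6,7-dimethoxy-1-[(Z)-4-methoxy-4-oxo-3-{[(triphenylphosphoranylidene)acetyl]oxy}but-2-enoyl]-1,2-dihydronaphthalene-2,3-dicarboxylate | COC(=O)C1=Cc2cc(OC)c(OC)cc2[C@@H](C(=O)/C=C(\OC(=O)C=P(c3ccccc3)(c3ccccc3)c3ccccc3)C(=O)OC)[C@@H]1C(=O)OCC
F2 | step 7 | 2-ethyl 3-methyl (1RS,2S)-1-[(ethylsulfanyl)carbonyl]-6,7-dimethoxy-1,2-dihydronaphthalene-2,3-dicarboxylate | COC(=O)C1=Cc2cc(OC)c(OC)cc2C(C(=O)SCC)[C@@H]1C(=O)OCC
F3 | step 7 | 2-ethyl 3-methyl (1RS,2S)-1-formyl-6,7-dimethoxy-1,2-dihydronaphthalene-2,3-dicarboxylate | COC(=O)C1=Cc2cc(OC)c(OC)cc2C(C=O)[C@@H]1C(=O)OCC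
F4 | step 7 | 2-ethyl 3-methyl (1RS,2S)-1-(1-hydroxy-4-methoxy-3,4-dioxobutyl)-6,7-dimethoxy-1,2-dihydronaphthalene-2,3-dicarboxylate (carbinol epimers) | COC(=O)C1=Cc2cc(OC)c(OC)cc2C(C(O)CC(=O)C(=O)OC)[C@@H]1C(=O)OCC
F5 | step 2 | racemic 1,1-diallyl 2-ethyl 3-formyl-6,7-dimethoxy-2H-naphthalene-1,1,2-tricarboxylate | O=CC1=Cc2cc(OC)c(OC)cc2C(C(=O)OCC=C)(C(=O)OCC=C)C1C(=O)OCC
F6 | step 2 | racemic 1,1-bis(allyloxycarbonyl)-2-(ethoxycarbonyl)-6,7-dimethoxy-1,2-dihydronaphthalene-3-carboxylic acid | O=C(O)C1=Cc2cc(OC)c(OC)cc2C(C(=O)OCC=C)(C(=O)OCC=C)C1C(=O)OCC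
F7 | step 2 | 1-phenylethylammonium (2R)-1,1-bis(allyloxycarbonyl)-2-(ethoxycarbonyl)-6,7-dimethoxy-1,2-dihydronaphthalene-3-carboxylate (the amine, a single enantiomer, is drawn without its configuration) | [O-]C(=O)C1=Cc2cc(OC)c(OC)cc2C(C(=O)OCC=C)(C(=O)OCC=C)[C@@H]1C(=O)OCC.CC([NH3+])c1ccccc1
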